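**Plan**

- Ring numbering used in the text: C1 = ketone carbon, C2 = methyl-bearing oxirane carbon, C3 = oxirane CH, C4 = CH2, C5 = CH carrying the side chain, C6 = CH–O-angeloyl. Locants inside compound names follow each compound's own IUPAC numbering.
- Retrosynthesis cuts C1–C2 and C4–C5 of the cyclohexanone. This splits the ring into a malate-type unit C1(=O)–C6(O)–C5, which carries the future side chain as an ester, and a (Z)-CH2–CH=C(CH3) unit.
- The feature that allows this is that C1 is an acyl carbon flanked by the O-bearing C6 and by the alkene-derived C2, while C5 is alpha to the side-chain carbon. C5 can therefore act as an enolate toward an allylic C4, and C2 as a vinyl anion toward an acyl C1.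
- Forward order: an acyclic hydroxy amide is closed to the only carbocycle by one-flask alkylation and cycloacylation. The ring is then adjusted (reduction, directed epoxidation, oxidation). The ester becomes the 2-substituted acrolein, followed by allylation, double esterification, metathesis and the side-chain oxirane.
- Stereochemistry: C6 is bought with D-aspartate. C5 follows from anti-alkylation of the chelated dianion, the C1 carbinol from Luche reduction, and the ring oxirane from hydroxyl-directed epoxidation. The side-chain carbinol and oxirane are set by reagent and catalyst control.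

Key step: step 5

Assumption: compounds 1, 4, 20 and 22 and all reagents are taken as commercial; (−)-Ipc2B(allyl) and the D-fructose-derived Shi ketone are assumed to show their usual facial preferences on these substrates.

**Route**

Step 1
Reactants: 1 (2R)-2-amino-4-tert-butoxy-4-oxobutanoic acid (D-aspartic acid 4-tert-butyl ester)
Product: 2 (2R)-4-tert-butoxy-2-hydroxy-4-oxobutanoic acid
Conditions: NaNO2, 1 M aq. H2SO4, 0 °C → rt
Reagents that add atoms: water O
Why: Deaminative hydroxylation by diazotisation should proceed with net retention (double inversion through the alpha-lactone), so the (R) centre of 1 becomes the C6–O centre, and the tert-butyl ester should survive cold dilute acid.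

Step 2
Reactants: 2 (2R)-4-tert-butoxy-2-hydroxy-4-oxobutanoic acid
Product: 3 tert-butyl (3R)-3-hydroxy-4-[methoxy(methyl)amino]-4-oxobutanoate
Conditions: MeNH(OMe)·HCl, EDC·HCl, HOBt, N-methylmorpholine, CH2Cl2, 0 °C → rt
Reagents that add atoms: N,O-dimethylhydroxylamine hydrochloride CNOC.Cl
Why: Carbodiimide amide coupling should give the Weinreb amide selectively, because the amine is far more nucleophilic than the secondary alcohol.

Step 3
Reactants: 4 but-2-yn-1-ol
Product: 5 (2Z)-3-iodobut-2-en-1-ol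
Conditions: NaAlH2(OCH2CH2OMe)2 (Red-Al), Et2O, 0 °C → rt; then I2, THF, −78 °C
Reagents that add atoms: iodine II
Why: Alkoxide-directed trans-hydroalumination places aluminium at C3, and iodinolysis with retention should give the (Z)-iodoalkene.

Step 4
Reactants: 5 (2Z)-3-iodobut-2-en-1-ol
Product: 6 (2Z)-1-bromo-3-iodobut-2-ene
Conditions: CBr4, PPh3, CH2Cl2, 0 °C
Reagents that add atoms: carbon tetrabromide BrC(Br)(Br)Br
Why: Appel bromination of the primary allylic alcohol leaves the vinyl iodide and the alkene geometry untouched.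

Step 5
Reactants: 3 tert-butyl (3R)-3-hydroxy-4-[methoxy(methyl)amino]-4-oxobutanoate; 6 (2Z)-1-bromo-3-iodobut-2-ene
Product: 9 tert-butyl (1S,6R)-6-hydroxy-4-methyl-5-oxocyclohex-3-ene-1-carboxylate, via alkylated hydroxy amide 7 (not isolated), via cyclic lithium hemiaminal 8 (not isolated)
Conditions: LiN(i-Pr)2 (LDA, 2.2 equiv), THF, −78 → −20 °C; 6, −78 → −10 °C; then t-BuLi (4.3 equiv), THF/Et2O/pentane, −100 → −78 °C; aq. NH4Cl
Reagents that add atoms: none
Why: Proposed new method: the dianion of 3 (lithium alkoxide plus ester enolate in a six-membered chelate) should be C-alkylated by the allylic bromide 6 anti to the amide-bearing substituent (Fráter–Seebach alkylation), which forms C4–C5 and sets C5 trans to the bought C6–O centre. tert-Butyllithium should then first return the liberated diisopropylamine to LDA and next exchange the vinyl iodide, and the (Z)-vinyllithium should attack the Weinreb amide in a 6-exo-trig acyl substitution that forms C1–C2; the closest known reaction type is the halogen–lithium-exchange-initiated cycloacylation of iodoalkenyl amides (Parham-type cyclisation). The alkene geometry fixed in 6 places the C–Li bond cis to the tether, so the carbocycle closes with the C2=C3 alkene inside the ring. The neighbouring lithium alkoxide and the methoxyamide should chelate the tetrahedral adduct 8, which would release the enone only on work-up and so prevent over-addition. The selectivity needed is attack on the amide and not 5-exo attack on the ester, and it is secured by the bulk and low electrophilicity of the tert-butyl ester. The ring closure creates no stereocentre, so C5 and C6 keep the configurations set by the alkylation and by 1.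

Step 6
Reactants: 9 tert-butyl (1S,6R)-6-hydroxy-4-methyl-5-oxocyclohex-3-ene-1-carboxylate
Product: 10 tert-butyl (1S,6R)-4-methyl-5-oxo-6-[(triethylsilyl)oxy]cyclohex-3-ene-1-carboxylate
Conditions: Et3SiCl, imidazole, DMF, 0 °C
Reagents that add atoms: chlorotriethylsilane CC[Si](Cl)(CC)CC
Why: Imidazole-promoted silylation of the only hydroxyl masks the C6 oxygen so that later oxidations act at C1 alone.

Step 7
Reactants: 10 tert-butyl (1S,6R)-4-methyl-5-oxo-6-[(triethylsilyl)oxy]cyclohex-3-ene-1-carboxylate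
Product: 11 tert-butyl (1S,5R,6R)-5-hydroxy-4-methyl-6-[(triethylsilyl)oxy]cyclohex-3-ene-1-carboxylate
Conditions: NaBH4, CeCl3·7H2O, MeOH, −78 → −40 °C
Reagents that add atoms: none
Why: Luche 1,2-reduction with axial hydride delivery to the half-chair should give the equatorial C1 alcohol, trans to the C6 silyl ether and cis to the C5 ester.

Step 8
Reactants: 11 tert-butyl (1S,5R,6R)-5-hydroxy-4-methyl-6-[(triethylsilyl)oxy]cyclohex-3-ene-1-carboxylate
Product: 13 (1R,5R,6R)-2-methyl-6-[(triethylsilyl)oxy]-5-[3-(trimethylsilyl)prop-1-en-2-yl]cyclohex-2-en-1-ol, via bis(silylmethyl) carbinol 12 (not isolated)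
Conditions: Me3SiCH2Li (excess), CeCl3 (anhydrous), THF, −78 °C → rt; then silica gel, CH2Cl2, rt
Reagents that add atoms: (trimethylsilyl)methyllithium [Li]C[Si](C)(C)C
Why: Double addition of the weakly basic organocerium reagent to the ester followed by Peterson elimination of one beta-silyl group (allylsilane synthesis from esters) should turn the ester into the 2-substituted allylsilane, the free alcohol only consuming one equivalent.

Step 9
Reactants: 13 (1R,5R,6R)-2-methyl-6-[(triethylsilyl)oxy]-5-[3-(trimethylsilyl)prop-1-en-2-yl]cyclohex-2-en-1-ol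
Product: 14 (1S,2S,3R,4R,6R)-1-methyl-3-[(triethylsilyl)oxy]-4-[3-(trimethylsilyl)prop-1-en-2-yl]-7-oxabicyclo[4.1.0]heptan-2-ol
Conditions: VO(acac)2 (cat.), t-BuOOH, CH2Cl2, 0 °C → rt
Reagents that add atoms: tert-butyl hydroperoxide CC(C)(C)OO
Why: Hydroxyl-directed vanadium-catalysed epoxidation should deliver oxygen to the C2=C3 alkene syn to the allylic C1 alcohol, so that the oxirane is cis to the hydroxyl and to the C5 side chain and trans to the silyloxy group, while the remote allylsilane alkene has no directing group.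

Step 10
Reactants: 14 (1S,2S,3R,4R,6R)-1-methyl-3-[(triethylsilyl)oxy]-4-[3-(trimethylsilyl)prop-1-en-2-yl]-7-oxabicyclo[4.1.0]heptan-2-ol
Product: 15 (1R,3R,4R,6R)-1-methyl-3-[(triethylsilyl)oxy]-4-[3-(trimethylsilyl)prop-1-en-2-yl]-7-oxabicyclo[4.1.0]heptan-2-one
Conditions: Dess–Martin periodinane, NaHCO3, CH2Cl2, 0 °C → rt
Reagents that add atoms: none
Why: Dess–Martin oxidation of the secondary epoxy alcohol should give the alpha,beta-epoxy ketone under neutral conditions that spare the oxirane and the allylsilane.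

Step 11
Reactants: 15 (1R,3R,4R,6R)-1-methyl-3-[(triethylsilyl)oxy]-4-[3-(trimethylsilyl)prop-1-en-2-yl]-7-oxabicyclo[4.1.0]heptan-2-one
Product: 17 (1R,3R,4R,6R)-3-hydroxy-4-(3-hydroxyprop-1-en-2-yl)-1-methyl-7-oxabicyclo[4.1.0]heptan-2-one, via epoxysilane 16 (not isolated)
Conditions: mCPBA, NaHCO3, CH2Cl2, 0 °C; then Bu4NF, AcOH, THF, 0 °C
Reagents that add atoms: 3-chloroperbenzoic acid OOC(=O)c1cccc(Cl)c1
Why: Prilezhaev epoxidation of the electron-rich allylsilane alkene and fluoride-induced anti-elimination of the beta-silyl epoxide should transpose it to the primary allylic alcohol, the same fluoride removing the triethylsilyl ether.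

Step 12
Reactants: 17 (1R,3R,4R,6R)-3-hydroxy-4-(3-hydroxyprop-1-en-2-yl)-1-methyl-7-oxabicyclo[4.1.0]heptan-2-one
Product: 18 (1R,3R,4R,6R)-3-hydroxy-1-methyl-4-(3-oxoprop-1-en-2-yl)-7-oxabicyclo[4.1.0]heptan-2-one
Conditions: TEMPO (cat.), PhI(OAc)2, CH2Cl2, rt
Reagents that add atoms: none
Why: Nitroxyl-catalysed oxidation should be selective for the primary allylic alcohol over the hindered secondary ketol.

Step 13
Reactants: 18 (1R,3R,4R,6R)-3-hydroxy-1-methyl-4-(3-oxoprop-1-en-2-yl)-7-oxabicyclo[4.1.0]heptan-2-one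
Product: 19 (1R,3R,4R,6R)-3-hydroxy-4-[(3S)-3-hydroxyhexa-1,5-dien-2-yl]-1-methyl-7-oxabicyclo[4.1.0]heptan-2-one
Conditions: (−)-Ipc2B(allyl), Et2O, −78 °C; then HOCH2CH2NH2, rt
Reagents that add atoms: (−)-B-allyldiisopinocampheylborane C=CCB([C@@H]1C[C@@H]2C[C@H]([C@H]1C)C2(C)C)[C@@H]1C[C@@H]2C[C@H]([C@H]1C)C2(C)C
Why: Brown asymmetric allylboration through the closed chair transition state should add allyl to one aldehyde face under reagent control and set the (S) carbinol, the aldehyde reacting far faster than the ring ketone.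

Step 14
Reactants: 19 (1R,3R,4R,6R)-3-hydroxy-4-[(3S)-3-hydroxyhexa-1,5-dien-2-yl]-1-methyl-7-oxabicyclo[4.1.0]heptan-2-one; 20 (2Z)-2-methylbut-2-enoic acid (angelic acid), two equivalents incorporated, one per hydroxyl
Product: 21 (1R,3R,4R,6R)-1-methyl-4-{(3S)-3-[(2Z)-2-methylbut-2-enoyloxy]hexa-1,5-dien-2-yl}-2-oxo-7-oxabicyclo[4.1.0]heptan-3-yl (2Z)-2-methylbut-2-enoate
Conditions: 20 (2.4 equiv), 2,4,6-trichlorobenzoyl chloride (2.4 equiv), Et3N, toluene, rt; then 19, toluene, 80 °C
Reagents that add atoms: (2Z)-2-methylbut-2-enoic acid (second equivalent of 20) C/C=C(/C)C(=O)O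
Why: Yamaguchi-type esterification, in which each of the two secondary alcohols of 19 takes one angeloyl group from the preformed mixed anhydride of 20 (two equivalents of acid in all), run without a nucleophilic amine catalyst, should limit Z-to-E isomerisation to tiglate.

Step 15
Reactants: 21 (1R,3R,4R,6R)-1-methyl-4-{(3S)-3-[(2Z)-2-methylbut-2-enoyloxy]hexa-1,5-dien-2-yl}-2-oxo-7-oxabicyclo[4.1.0]heptan-3-yl (2Z)-2-methylbut-2-enoate; 22 2-methylbut-2-ene
Product: 23 (1R,3R,4R,6R)-1-methyl-4-{(3S)-6-methyl-3-[(2Z)-2-methylbut-2-enoyloxy]hepta-1,5-dien-2-yl}-2-oxo-7-oxabicyclo[4.1.0]heptan-3-yl (2Z)-2-methylbut-2-enoate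
Conditions: 22 (excess), second-generation Grubbs catalyst RuCl2(=CHPh)(PCy3)(H2IMes) (cat.), CH2Cl2, 40 °C
Reagents that add atoms: none
Why: Olefin cross-metathesis of the only monosubstituted alkene with 2-methylbut-2-ene should install the prenyl terminus, the 1,1-disubstituted and conjugated ester alkenes being unreactive.

Step 16
Reactants: 23 (1R,3R,4R,6R)-1-methyl-4-{(3S)-6-methyl-3-[(2Z)-2-methylbut-2-enoyloxy]hepta-1,5-dien-2-yl}-2-oxo-7-oxabicyclo[4.1.0]heptan-3-yl (2Z)-2-methylbut-2-enoate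
Product: 24 (1R,3R,4R,6R)-4-{(3S)-4-[(2R)-3,3-dimethyloxiran-2-yl]-3-[(2Z)-2-methylbut-2-enoyloxy]but-1-en-2-yl}-1-methyl-2-oxo-7-oxabicyclo[4.1.0]heptan-3-yl (2Z)-2-methylbut-2-enoate (target)
Conditions: D-fructose-derived Shi ketone (cat.), Oxone (2KHSO5·KHSO4·K2SO4), K2CO3, Bu4NHSO4, MeCN/dimethoxymethane/aq. buffer, 0 °C
Reagents that add atoms: potassium peroxymonosulfate [K+].[O-]S(=O)(=O)OO
Why: Shi asymmetric epoxidation through the spiro transition state should oxidise only the electron-rich trisubstituted alkene and set the (R) oxirane centre, the angelates and the 1,1-disubstituted alkene being too electron-poor or hindered.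

**Compound list**

1 | (2R)-2-amino-4-tert-butoxy-4-oxobutanoic acid | CC(C)(C)OC(=O)C[C@@H](N)C(=O)O | starting material
2 | (2R)-4-tert-butoxy-2-hydroxy-4-oxobutanoic acid | CC(C)(C)OC(=O)C[C@@H](O)C(=O)O | intermediate
3 | tert-butyl (3R)-3-hydroxy-4-[methoxy(methyl)amino]-4-oxobutanoate | CC(C)(C)OC(=O)C[C@@H](O)C(=O)N(C)OC | intermediate
4 | but-2-yn-1-ol | CC#CCO | starting material
5 | (2Z)-3-iodobut-2-en-1-ol | C/C(I)=C/CO | intermediate
6 | (2Z)-1-bromo-3-iodobut-2-ene | C/C(I)=C/CBr | intermediate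
7 | tert-butyl (2S,3R)-3-hydroxy-2-[(2Z)-3-iodobut-2-en-1-yl]-4-[methoxy(methyl)amino]-4-oxobutanoate (lithium alkoxide in the flask) | CC(C)(C)OC(=O)[C@@H](C/C=C(/C)I)[C@@H](O)C(=O)N(C)OC | intermediate
8 | tert-butyl (1S,6R)-5,6-dihydroxy-5-[methoxy(methyl)amino]-4-methylcyclohex-3-ene-1-carboxylate (dilithium salt in the flask, C5 undefined) | CC(C)(C)OC(=O)[C@H]1CC=C(C)C(O)(N(C)OC)[C@@H]1O | intermediate
9 | tert-butyl (1S,6R)-6-hydroxy-4-methyl-5-oxocyclohex-3-ene-1-carboxylate | CC(C)(C)OC(=O)[C@H]1CC=C(C)C(=O)[C@@H]1O | intermediate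
10 | tert-butyl (1S,6R)-4-methyl-5-oxo-6-[(triethylsilyl)oxy]cyclohex-3-ene-1-carboxylate | CC(C)(C)OC(=O)[C@H]1CC=C(C)C(=O)[C@@H]1O[Si](CC)(CC)CC | intermediate
11 | tert-butyl (1S,5R,6R)-5-hydroxy-4-methyl-6-[(triethylsilyl)oxy]cyclohex-3-ene-1-carboxylate | CC(C)(C)OC(=O)[C@H]1CC=C(C)[C@@H](O)[C@@H]1O[Si](CC)(CC)CC | intermediate
12 | (1R,5S,6R)-5-[2-hydroxy-1,3-bis(trimethylsilyl)propan-2-yl]-2-methyl-6-[(triethylsilyl)oxy]cyclohex-2-en-1-ol | C[Si](C)(C)CC(O)(C[Si](C)(C)C)[C@H]1CC=C(C)[C@@H](O)[C@@H]1O[Si](CC)(CC)CC | intermediate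
13 | (1R,5R,6R)-2-methyl-6-[(triethylsilyl)oxy]-5-[3-(trimethylsilyl)prop-1-en-2-yl]cyclohex-2-en-1-ol | C=C(C[Si](C)(C)C)[C@H]1CC=C(C)[C@@H](O)[C@@H]1O[Si](CC)(CC)CC | intermediate
14 | (1S,2S,3R,4R,6R)-1-methyl-3-[(triethylsilyl)oxy]-4-[3-(trimethylsilyl)prop-1-en-2-yl]-7-oxabicyclo[4.1.0]heptan-2-ol (oxirane cis to hydroxyl and side chain) | C=C(C[Si](C)(C)C)[C@H]1C[C@H]2O[C@@]2(C)[C@@H](O)[C@@H]1O[Si](CC)(CC)CC | intermediate
15 | (1R,3R,4R,6R)-1-methyl-3-[(triethylsilyl)oxy]-4-[3-(trimethylsilyl)prop-1-en-2-yl]-7-oxabicyclo[4.1.0]heptan-2-one | C=C(C[Si](C)(C)C)[C@H]1C[C@H]2O[C@@]2(C)C(=O)[C@@H]1O[Si](CC)(CC)CC | intermediate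
16 | 15 with the side-chain alkene epoxidised: 1-methyl-3-[(triethylsilyl)oxy]-4-{2-[(trimethylsilyl)methyl]oxiran-2-yl}-7-oxabicyclo[4.1.0]heptan-2-one, ring configuration as in 15, both oxirane epimers | C[Si](C)(C)CC1(CO1)[C@H]1C[C@H]2O[C@@]2(C)C(=O)[C@@H]1O[Si](CC)(CC)CC | intermediate
17 | (1R,3R,4R,6R)-3-hydroxy-4-(3-hydroxyprop-1-en-2-yl)-1-methyl-7-oxabicyclo[4.1.0]heptan-2-one | C=C(CO)[C@H]1C[C@H]2O[C@@]2(C)C(=O)[C@@H]1O | intermediate
18 | (1R,3R,4R,6R)-3-hydroxy-1-methyl-4-(3-oxoprop-1-en-2-yl)-7-oxabicyclo[4.1.0]heptan-2-one | C=C(C=O)[C@H]1C[C@H]2O[C@@]2(C)C(=O)[C@@H]1O | intermediate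
19 | (1R,3R,4R,6R)-3-hydroxy-4-[(3S)-3-hydroxyhexa-1,5-dien-2-yl]-1-methyl-7-oxabicyclo[4.1.0]heptan-2-one | C=C([C@H](CC=C)O)[C@H]1C[C@H]2O[C@@]2(C)C(=O)[C@@H]1O | intermediate
20 | (2Z)-2-methylbut-2-enoic acid (angelic acid) | C/C=C(/C)C(=O)O | starting material
21 | (1R,3R,4R,6R)-1-methyl-4-{(3S)-3-[(2Z)-2-methylbut-2-enoyloxy]hexa-1,5-dien-2-yl}-2-oxo-7-oxabicyclo[4.1.0]heptan-3-yl (2Z)-2-methylbut-2-enoate | C=C([C@H](CC=C)OC(=O)/C(C)=C\C)[C@H]1C[C@H]2O[C@@]2(C)C(=O)[C@@H]1OC(=O)/C(C)=C\C | intermediate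
22 | 2-methylbut-2-ene | CC=C(C)C | starting material
23 | (1R,3R,4R,6R)-1-methyl-4-{(3S)-6-methyl-3-[(2Z)-2-methylbut-2-enoyloxy]hepta-1,5-dien-2-yl}-2-oxo-7-oxabicyclo[4.1.0]heptan-3-yl (2Z)-2-methylbut-2-enoate | C=C([C@H](CC=C(C)C)OC(=O)/C(C)=C\C)[C@H]1C[C@H]2O[C@@]2(C)C(=O)[C@@H]1OC(=O)/C(C)=C\C | intermediate
24 | (1R,3R,4R,6R)-4-{(3S)-4-[(2R)-3,3-dimethyloxiran-2-yl]-3-[(2Z)-2-methylbut-2-enoyloxy]but-1-en-2-yl}-1-methyl-2-oxo-7-oxabicyclo[4.1.0]heptan-3-yl (2Z)-2-methylbut-2-enoate | C=C([C@H](C[C@H]1OC1(C)C)OC(=O)/C(C)=C\C)[C@H]1C[C@H]2O[C@@]2(C)C(=O)[C@@H]1OC(=O)/C(C)=C\C | target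

**Step count and risks**

Total step count: 16. Longest linear sequence: 14 steps (steps 1, 2 and 5 to 16); steps 3 and 4 form the two-step branch to 6.

Steps most likely to fail:

Step 5 (Proposed new method). The one-flask sequence may fail through proton quench of the vinyllithium, intermolecular attack of tert-butyllithium on the amide, loss of the N–O bond under excess base, erosion of the anti-selectivity of the alkylation, or re-enolisation of the alkylated ester by the regenerated amide base. The fallback sets out from 3 and 6 and returns at 10, using known chemistry only. The Fráter–Seebach alkylation is stopped after the first stage and 7 is isolated. Silylation with Et3SiCl and imidazole gives tert-butyl (2S,3R)-2-[(2Z)-3-iodobut-2-en-1-yl]-4-[methoxy(methyl)amino]-4-oxo-3-[(triethylsilyl)oxy]butanoate F1. Reduction with i-Bu2AlH at −78 °C gives tert-butyl (2S,3R)-2-[(2Z)-3-iodobut-2-en-1-yl]-4-oxo-3-[(triethylsilyl)oxy]butanoate F2. Intramolecular Nozaki–Hiyama–Kishi addition (CrCl2, catalytic NiCl2, DMSO) closes C1–C2 and gives tert-butyl (1S,6R)-5-hydroxy-4-methyl-6-[(triethylsilyl)oxy]cyclohex-3-ene-1-carboxylate F3 as a mixture at the carbinol. Dess–Martin oxidation converges this mixture on 10.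

Step 8. The second addition to the hindered tert-butyl ester may stall, or the intermediate ketone may be enolised, so that no allylsilane forms. The fallback sets out from 11 and returns at 13. The tert-butyl ester is cleaved with Me3SiOTf and 2,6-lutidine followed by aqueous work-up to (1S,5R,6R)-5-hydroxy-4-methyl-6-[(triethylsilyl)oxy]cyclohex-3-ene-1-carboxylic acid F4. Methylation with Me3SiCHN2 gives methyl (1S,5R,6R)-5-hydroxy-4-methyl-6-[(triethylsilyl)oxy]cyclohex-3-ene-1-carboxylate F5. The unhindered methyl ester is then taken to 13 with Me3SiCH2MgCl and CeCl3 followed by silica gel.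

Step 14. The angeloyl group may isomerise to tigloyl during activation, and acylation of the hindered hydroxyl next to the ketone may be slow, so that the double esterification stops at a mono-ester. The fallback sets out from 19 and returns at 21 by building the Z-alkenes after acylation. Both hydroxyls are esterified with 2-[bis(2,2,2-trifluoroethoxy)phosphoryl]propanoic acid (DCC, DMAP) to give (1R,3R,4R,6R)-4-[(3S)-3-{2-[bis(2,2,2-trifluoroethoxy)phosphoryl]propanoyloxy}hexa-1,5-dien-2-yl]-1-methyl-2-oxo-7-oxabicyclo[4.1.0]heptan-3-yl 2-[bis(2,2,2-trifluoroethoxy)phosphoryl]propanoate F6. A Still–Gennari olefination with acetaldehyde (KN(SiMe3)2, 18-crown-6, THF, −78 °C) should then give the two (Z)-2-methylbut-2-enoates of 21.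

Further compounds
F1 | step 5 | tert-butyl (2S,3R)-2-[(2Z)-3-iodobut-2-en-1-yl]-4-[methoxy(methyl)amino]-4-oxo-3-[(triethylsilyl)oxy]butanoate | CC(C)(C)OC(=O)[C@@H](C/C=C(/C)I)[C@@H](O[Si](CC)(CC)CC)C(=O)N(C)OC
F2 | step 5 | tert-butyl (2S,3R)-2-[(2Z)-3-iodobut-2-en-1-yl]-4-oxo-3-[(triethylsilyl)oxy]butanoate | CC(C)(C)OC(=O)[C@@H](C/C=C(/C)I)[C@@H](O[Si](CC)(CC)CC)C=O
F3 | step 5 | tert-butyl (1S,6R)-5-hydroxy-4-methyl-6-[(triethylsilyl)oxy]cyclohex-3-ene-1-carboxylate (both C5 epimers) | CC(C)(C)OC(=O)[C@H]1CC=C(C)C(O)[C@@H]1O[Si](CC)(CC)CC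
F4 | step 8 | (1S,5R,6R)-5-hydroxy-4-methyl-6-[(triethylsilyl)oxy]cyclohex-3-ene-1-carboxylic acid | OC(=O)[C@H]1CC=C(C)[C@@H](O)[C@@H]1O[Si](CC)(CC)CC
F5 | step 8 | methyl (1S,5R,6R)-5-hydroxy-4-methyl-6-[(triethylsilyl)oxy]cyclohex-3-ene-1-carboxylate | COC(=O)[C@H]1CC=C(C)[C@@H](O)[C@@H]1O[Si](CC)(CC)CC
F6 | step 14 | (1R,3R,4R,6R)-4-[(3S)-3-{2-[bis(2,2,2-trifluoroethoxy)phosphoryl]propanoyloxy}hexa-1,5-dien-2-yl]-1-methyl-2-oxo-7-oxabicyclo[4.1.0]heptan-3-yl 2-[bis(2,2,2-trifluoroethoxy)phosphoryl]propanoate | C=C([C@H](CC=C)OC(=O)C(C)P(=O)(OCC(F)(F)F)OCC(F)(F)F)[C@H]1C[C@H]2O[C@@]2(C)C(=O)[C@@H]1OC(=O)C(C)P(=O)(OCC(F)(F)F)OCC(F)(F)F
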